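## Retrosynthetic overview

1. The ten-membered carbocycle is closed last, by ring-closing metathesis across C4=C5 of an open-chain tiglate carrying a propenyl group on C6 and a 1,1-disubstituted olefin at C4; the medium ring is expected to enforce the Z olefin.
2. The C8 tiglate is installed by Mitsunobu inversion, because the preceding C7–C8 bond formation delivers the 8-epi alcohol.
3. The C7–C8 bond comes from a zinc Barbier allylation of a keto aldehyde (C1–C4, C8–C10) with a 3-(bromomethyl)butenolide (C5–C7, C11–C13); it sets C7 and C8 and unveils the exocyclic methylene.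
4. Butenolide: Sharpless kinetic resolution of hexa-1,4-dien-3-ol (C6), acylation with 2-(bromomethyl)acrylic acid, ring-closing metathesis. Keto aldehyde: Seebach alkylation of (S)-lactic acid (C10), ozonolysis/lactonisation, Grignard addition of an isoprenol-derived unit, oxidation.
5. Ring order: butenolide first, ten-membered ring last.

Assumption: positions are named by germacrane numbering (C1 ketone, C10 carbinol, C8 ester carbon, C6 lactone O-carbon, C11–C13 lactone carbons); the goal is the (6R,7R,8R,10R)-4Z compound with the (E)-2-methylbut-2-enoate (tiglate), as the SMILES encodes.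

## Route

Step 1
Reactants: 1 (E)-but-2-enal (crotonaldehyde); 2 vinylmagnesium bromide
Product: 3 rac-(4E)-hexa-1,4-dien-3-ol
Conditions: THF, −78 → 0 °C; sat. aq NH4Cl
Reagents that add atoms: none
Why: 1,2-Grignard addition of the vinyl nucleophile to the enal carbonyl gives the bis-allylic alcohol as the racemate, which is resolved in the next step.

Step 2
Reactants: 3 rac-(4E)-hexa-1,4-dien-3-ol
Product: 4 (3S,4E)-hexa-1,4-dien-3-ol
Conditions: Ti(OiPr)4 (10 mol%), D-(−)-diisopropyl tartrate (15 mol%), tBuOOH (0.6 equiv), 4 Å MS, CH2Cl2, −20 °C, stopped at about 55–60% conversion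
Reagents that add atoms: none
Why: Sharpless kinetic resolution: with the D-(−)-tartrate the (R)-enantiomer is epoxidised at its (E)-propenyl group much faster (the vinyl group is almost inert), so the unreacted (S)-alcohol, which carries the future C6 configuration, is recovered in high ee.

Step 3
Reactants: 4 (3S,4E)-hexa-1,4-dien-3-ol; 5 2-(bromomethyl)prop-2-enoic acid
Product: 6 (3S,4E)-hexa-1,4-dien-3-yl 2-(bromomethyl)prop-2-enoate
Conditions: DCC, DMAP (5 mol%), CH2Cl2, 0 °C → rt
Reagents that add atoms: none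
Why: Steglich esterification acylates the secondary alcohol without touching its stereocentre and brings in the carbons that become C11–C13.

Step 4
Reactants: 6 (3S,4E)-hexa-1,4-dien-3-yl 2-(bromomethyl)prop-2-enoate
Product: 7 (5R)-3-(bromomethyl)-5-[(1E)-prop-1-en-1-yl]furan-2(5H)-one
Conditions: second-generation Grubbs catalyst [(H2IMes)(PCy3)Cl2Ru=CHPh] (5 mol%), CH2Cl2 (5 mM), 40 °C
Reagents that add atoms: none
Why: Ring-closing metathesis: the ruthenium carbene loads on the terminal vinyl group and closes onto the acrylate to give the five-membered butenolide, while the internal propenyl group survives and the stereocentre is untouched (any 5-vinyl by-product from initiation at the propenyl group is a different compound and is removed by chromatography).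

Step 5
Reactants: 8 (S)-lactic acid; 9 pivalaldehyde (2,2-dimethylpropanal)
Product: 10 (2S,5S)-2-tert-butyl-5-methyl-1,3-dioxolan-4-one (cis)
Conditions: TsOH·H2O (cat.), H2SO4 (cat.), pentane, reflux, Dean–Stark; recrystallised from pentane at −78 °C
Reagents that add atoms: none
Why: Acid-catalysed acetalisation (Seebach self-regeneration of stereocentres) gives mainly the cis-dioxolanone, purified by crystallisation, whose acetal carbon stores the chirality of lactic acid.

Step 6
Reactants: 10 (2S,5S)-2-tert-butyl-5-methyl-1,3-dioxolan-4-one; 11 allyl bromide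
Product: 13 (2S,5R)-2-tert-butyl-5-methyl-5-(prop-2-en-1-yl)-1,3-dioxolan-4-one, via lithium enolate 12 (not isolated)
Conditions: LiN(iPr)2 (LDA), THF, −78 °C; then allyl bromide, −78 → −20 °C
Reagents that add atoms: none
Why: Enolate alkylation: the planar lithium enolate is allylated on the face anti to the tert-butyl group, so allyl replaces H with net retention and the quaternary carbinol carbon (future C10) is set.

Step 7
Reactants: 13 (2S,5R)-2-tert-butyl-5-methyl-5-(prop-2-en-1-yl)-1,3-dioxolan-4-one
Product: 16 (3R)-3-hydroxy-3-methyloxolan-2-one, via dioxolanone aldehyde 14 (not isolated), via hydroxyethyl dioxolanone 15 (not isolated)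
Conditions: O3, CH2Cl2/MeOH, −78 °C; Me2S, −78 °C → rt; NaBH4, 0 °C; then aq HCl (pH 2), rt
Reagents that add atoms: ozone, [O-][O+]=O
Why: Ozonolysis with reductive work-up cuts the allyl group to a 2-hydroxyethyl arm, whose hydroxyl opens the activated acetal ester by intramolecular transacylation (lactonisation) with loss of pivalaldehyde; the quaternary centre is not involved.

Step 8
Reactants: 17 3-methylbut-3-en-1-ol (isoprenol)
Product: 18 4-bromo-2-methylbut-1-ene
Conditions: CBr4, PPh3, CH2Cl2, 0 °C → rt
Reagents that add atoms: carbon tetrabromide, BrC(Br)(Br)Br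
Why: Appel bromination converts the primary alcohol to the bromide by SN2 displacement of the alkoxyphosphonium group without touching the 1,1-disubstituted olefin.

Step 9
Reactants: 16 (3R)-3-hydroxy-3-methyloxolan-2-one; 18 4-bromo-2-methylbut-1-ene
Product: 21 (3R)-1,3-dihydroxy-3,7-dimethyloct-7-en-4-one, via Grignard reagent 19 (not isolated), via cyclic hemiketal 20 (not isolated)
Conditions: 18, Mg turnings, I2 (cat.), THF, reflux; then 16 added to 2.3 equiv of the Grignard solution at −78 → −20 °C; sat. aq NH4Cl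
Reagents that add atoms: none
Why: Grignard mono-addition to a lactone: one equivalent deprotonates the tertiary OH, the second adds to the lactone carbonyl, and the chelated magnesium hemiketal does not collapse at low temperature, so work-up gives the hemiketal and its open γ-hydroxy ketone tautomer with C10 untouched.

Step 10
Reactants: 21 (3R)-1,3-dihydroxy-3,7-dimethyloct-7-en-4-one
Product: 22 (3R)-3-hydroxy-3,7-dimethyl-4-oxooct-7-enal
Conditions: TEMPO (10 mol%), PhI(OAc)2 (1.2 equiv), CH2Cl2, rt; used crude at once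
Reagents that add atoms: none
Why: TEMPO-catalysed oxidation is selective for the primary alcohol of the open-chain tautomer (the tertiary and hemiketal hydroxyls cannot be oxidised) and stops at the aldehyde.

Step 11
Reactants: 7 (5R)-3-(bromomethyl)-5-[(1E)-prop-1-en-1-yl]furan-2(5H)-one; 22 (3R)-3-hydroxy-3,7-dimethyl-4-oxooct-7-enal
Product: 24 (4R,5R)-4-[(1S,3R)-1,3-dihydroxy-3,7-dimethyl-4-oxooct-7-en-1-yl]-3-methylidene-5-[(1E)-prop-1-en-1-yl]oxolan-2-one, via allylzinc bromide 23 (not isolated)
Conditions: Zn dust (3 equiv), THF/sat. aq NH4Cl (2:1), 0 °C → rt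
Reagents that add atoms: none
Why: Zinc Barbier allylation (SE2'): the allylzinc adds through its γ-carbon in a chair Zimmerman–Traxler transition state, anti to the C6 propenyl group (C7 R, trans-lactone) and with the aldehyde chain equatorial, which for the ring-fixed E-type allyl unit gives the C7/C8 anti (8S) alcohol and the α-methylene lactone, while the hindered ketone is not attacked.

Step 12
Reactants: 24 (4R,5R)-4-[(1S,3R)-1,3-dihydroxy-3,7-dimethyl-4-oxooct-7-en-1-yl]-3-methylidene-5-[(1E)-prop-1-en-1-yl]oxolan-2-one; 25 tiglic acid [(2E)-2-methylbut-2-enoic acid]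
Product: 26 (1R,3R)-3-hydroxy-3,7-dimethyl-1-[(2R,3R)-4-methylidene-5-oxo-2-[(1E)-prop-1-en-1-yl]oxolan-3-yl]-4-oxooct-7-en-1-yl (2E)-2-methylbut-2-enoate
Conditions: PPh3, DIAD, toluene, 0 °C → rt
Reagents that add atoms: none
Why: Mitsunobu esterification: the secondary C8 alkoxyphosphonium is displaced by tiglate with SN2 inversion (8S → 8R), while the tertiary C10 alcohol cannot be activated.

Step 13
Reactants: 26 (1R,3R)-3-hydroxy-3,7-dimethyl-1-[(2R,3R)-4-methylidene-5-oxo-2-[(1E)-prop-1-en-1-yl]oxolan-3-yl]-4-oxooct-7-en-1-yl (2E)-2-methylbut-2-enoate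
Product: 27 (3aR,4R,6R,10Z,11aR)-6-hydroxy-6,10-dimethyl-3-methylidene-2,7-dioxo-2,3,3a,4,5,6,7,8,9,11a-decahydrocyclodeca[b]furan-4-yl (2E)-2-methylbut-2-enoate (target)
Conditions: second-generation Grubbs catalyst [(H2IMes)(PCy3)Cl2Ru=CHPh] (15 mol% in portions), toluene (1 mM), 80 °C
Reagents that add atoms: none
Why: Ring-closing metathesis at high dilution joins the propenyl and 1,1-disubstituted olefins with loss of propene to close the ten-membered ring, in which the new trisubstituted C4=C5 olefin is expected to take the less strained ring-Z geometry; the electron-poor methylene-lactone and tiglate olefins do not compete and no stereocentre is touched.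

## Compound list

1 | (E)-but-2-enal (crotonaldehyde) | C/C=C/C=O | starting material
2 | vinylmagnesium bromide | C=C[Mg]Br | starting material
3 | rac-(4E)-hexa-1,4-dien-3-ol | C=CC(O)/C=C/C | intermediate
4 | (3S,4E)-hexa-1,4-dien-3-ol | C=C[C@H](O)/C=C/C | intermediate
5 | 2-(bromomethyl)prop-2-enoic acid | C=C(CBr)C(=O)O | starting material
6 | (3S,4E)-hexa-1,4-dien-3-yl 2-(bromomethyl)prop-2-enoate | C=C[C@H](OC(=O)C(=C)CBr)/C=C/C | intermediate
7 | (5R)-3-(bromomethyl)-5-[(1E)-prop-1-en-1-yl]furan-2(5H)-one | O=C1O[C@H](/C=C/C)C=C1CBr | intermediate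
8 | (S)-lactic acid [(2S)-2-hydroxypropanoic acid] | C[C@H](O)C(=O)O | starting material
9 | pivalaldehyde (2,2-dimethylpropanal) | CC(C)(C)C=O | starting material
10 | (2S,5S)-2-tert-butyl-5-methyl-1,3-dioxolan-4-one (cis) | C[C@@H]1O[C@H](C(C)(C)C)OC1=O | intermediate
11 | allyl bromide (3-bromoprop-1-ene) | C=CCBr | starting material
12 | lithium (2S)-2-tert-butyl-5-methyl-1,3-dioxol-4-olate (enolate of 10) | [Li+].[O-]C1=C(C)O[C@H](C(C)(C)C)O1 | intermediate
13 | (2S,5R)-2-tert-butyl-5-methyl-5-(prop-2-en-1-yl)-1,3-dioxolan-4-one | C[C@]1(CC=C)O[C@H](C(C)(C)C)OC1=O | intermediate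
14 | [(2S,4R)-2-tert-butyl-4-methyl-5-oxo-1,3-dioxolan-4-yl]acetaldehyde | C[C@]1(CC=O)O[C@H](C(C)(C)C)OC1=O | intermediate
15 | (2S,5R)-2-tert-butyl-5-(2-hydroxyethyl)-5-methyl-1,3-dioxolan-4-one | C[C@]1(CCO)O[C@H](C(C)(C)C)OC1=O | intermediate
16 | (3R)-3-hydroxy-3-methyloxolan-2-one | C[C@@]1(O)CCOC1=O | intermediate
17 | 3-methylbut-3-en-1-ol (isoprenol) | C=C(C)CCO | starting material
18 | 4-bromo-2-methylbut-1-ene | C=C(C)CCBr | intermediate
19 | (3-methylbut-3-en-1-yl)magnesium bromide | C=C(C)CC[Mg]Br | intermediate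
20 | (3R)-3-methyl-2-(3-methylbut-3-en-1-yl)oxolane-2,3-diol (cyclic hemiketal, both C2 epimers) | C[C@@]1(O)CCOC1(O)CCC(C)=C | intermediate
21 | (3R)-1,3-dihydroxy-3,7-dimethyloct-7-en-4-one | OCC[C@@](C)(O)C(=O)CCC(C)=C | intermediate
22 | (3R)-3-hydroxy-3,7-dimethyl-4-oxooct-7-enal | O=CC[C@@](C)(O)C(=O)CCC(C)=C | intermediate
23 | {[(5R)-2-oxo-5-[(1E)-prop-1-en-1-yl]-2,5-dihydrofuran-3-yl]methyl}zinc bromide | O=C1O[C@H](/C=C/C)C=C1C[Zn]Br | intermediate
24 | (4R,5R)-4-[(1S,3R)-1,3-dihydroxy-3,7-dimethyl-4-oxooct-7-en-1-yl]-3-methylidene-5-[(1E)-prop-1-en-1-yl]oxolan-2-one | C=C1C(=O)O[C@H](/C=C/C)[C@H]1[C@@H](O)C[C@@](C)(O)C(=O)CCC(C)=C | intermediate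
25 | tiglic acid [(2E)-2-methylbut-2-enoic acid] | C/C=C(\C)C(=O)O | starting material
26 | (1R,3R)-3-hydroxy-3,7-dimethyl-1-[(2R,3R)-4-methylidene-5-oxo-2-[(1E)-prop-1-en-1-yl]oxolan-3-yl]-4-oxooct-7-en-1-yl (2E)-2-methylbut-2-enoate | C=C1C(=O)O[C@H](/C=C/C)[C@H]1[C@H](OC(=O)/C(C)=C/C)C[C@@](C)(O)C(=O)CCC(C)=C | intermediate
27 | (3aR,4R,6R,10Z,11aR)-6-hydroxy-6,10-dimethyl-3-methylidene-2,7-dioxo-2,3,3a,4,5,6,7,8,9,11a-decahydrocyclodeca[b]furan-4-yl (2E)-2-methylbut-2-enoate | C=C1C(=O)O[C@@H]2/C=C(/C)CCC(=O)[C@](C)(O)C[C@@H](OC(=O)/C(C)=C/C)[C@@H]12 | target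

## Step count and risks

Total step count: 13.
Longest linear sequence: 8 steps (steps 5, 6, 7, 9, 10, 11, 12, 13, from (S)-lactic acid 8). The other branches are steps 1–4 (butenolide 7) and step 8 (bromide 18).

Three steps most likely to fail:

Step 13 (macrocyclic ring-closing metathesis). The ring is strained, one olefin partner is 1,1-disubstituted, and oligomerisation or the wrong olefin geometry can compete. The fallback sets out from alcohol 24 and closes the ring before the ester is in place. There the free C8 hydroxyl, partly tied up as the C8–O–C1 hemiketal, gives the chain a different conformational bias. The same ruthenium catalyst in dilute toluene at 80 °C would give the macrocyclic 8-epi alcohol (3aR,4S,6R,10Z,11aR)-4,6-dihydroxy-6,10-dimethyl-3-methylidene-3a,4,5,6,8,9-hexahydrocyclodeca[b]furan-2,7(3H,11aH)-dione F1. Mitsunobu esterification of F1 with tiglic acid 25 (PPh3, DIAD) then inverts C8 and comes back to the route at 27.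

Step 12 (Mitsunobu inversion). The C8 alcohol is hindered, tiglic acid is a weak pronucleophile, the γ-hydroxy ketone can hide as a hemiketal, and elimination is possible. The fallback sets out from 24. Selective sulfonylation of the secondary hydroxyl with chloromethanesulfonyl chloride and pyridine (CH2Cl2, 0 °C) gives (1S,3R)-3-hydroxy-3,7-dimethyl-1-[(2R,3S)-4-methylidene-5-oxo-2-[(1E)-prop-1-en-1-yl]oxolan-3-yl]-4-oxooct-7-en-1-yl chloromethanesulfonate F2. This is displaced with inversion by caesium tiglate F3 (made from 25 and Cs2CO3; 18-crown-6, toluene, 60–80 °C), and the sequence comes back at 26.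

Step 11 (Barbier coupling). Aldehyde 22 is a sensitive β-hydroxy 1,4-keto aldehyde, the diastereoselectivity rests on the chair transition state, and the product could translactonise to the C8 oxygen. The fallback sets out from bromolactone 7. Borylation with B2pin2 and catalytic Pd2(dba)3 (zerovalent palladium; THF, 60 °C) gives the isolable allylboronate (5R)-5-[(1E)-prop-1-en-1-yl]-3-[(4,4,5,5-tetramethyl-1,3,2-dioxaborolan-2-yl)methyl]furan-2(5H)-one F4. F4 adds to aldehyde 22 under Sc(OTf)3 catalysis (toluene, 0 °C) through the same closed chair transition state under anhydrous, non-reducing conditions, and the sequence comes back at 24.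

Further compounds

F1 | step 13 | (3aR,4S,6R,10Z,11aR)-4,6-dihydroxy-6,10-dimethyl-3-methylidene-3a,4,5,6,8,9-hexahydrocyclodeca[b]furan-2,7(3H,11aH)-dione | C=C1C(=O)O[C@@H]2/C=C(/C)CCC(=O)[C@](C)(O)C[C@H](O)[C@@H]12
F2 | step 12 | (1S,3R)-3-hydroxy-3,7-dimethyl-1-[(2R,3S)-4-methylidene-5-oxo-2-[(1E)-prop-1-en-1-yl]oxolan-3-yl]-4-oxooct-7-en-1-yl chloromethanesulfonate | C=C1C(=O)O[C@H](/C=C/C)[C@H]1[C@@H](OS(=O)(=O)CCl)C[C@@](C)(O)C(=O)CCC(C)=C
F3 | step 12 | caesium (2E)-2-methylbut-2-enoate (caesium tiglate) | C/C=C(\C)C(=O)[O-].[Cs+]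
F4 | step 11 | (5R)-5-[(1E)-prop-1-en-1-yl]-3-[(4,4,5,5-tetramethyl-1,3,2-dioxaborolan-2-yl)methyl]furan-2(5H)-one | O=C1O[C@H](/C=C/C)C=C1CB2OC(C)(C)C(C)(C)O2
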